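- The target in this flask can be reckoned from the ochre run, which has the same 0.10 M of starting material and was last read at the flask's time (90.0 min) but holds half the free enzyme.

| flask | starting material | gas | free enzyme | remark | time |
|---|---|---|---|---|---|
| amber | 0.067 M | 21 mM (held) | 0.01 mol% | run made earlier |  |
| red | 0.15 M | 21 mM (held) | 0.01 mol% | run made earlier |  |
| ochre | 0.10 M | 21 mM (held) | 0.005 mol% | run made earlier |  |
| flask | 0.10 M | 21 mM (held) | 0.01 mol% |  | 1.5 h |

| run | time / min | target / % | starting material / % |
|---|---|---|---|
| amber | 8.00 | 0.9 | 99.4 |
| amber | 12.0 | 2.3 | 97.5 |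
| amber | 15.0 | 2.5 | 97.7 |
| amber | 25.0 | 4.0 | 95.7 |
| amber | 40.0 | 7.8 | 92.6 |
| amber | 60.0 | 11.4 | 88.0 |
| amber | 90.0 | 16.7 | 82.6 |
| red | 8.00 | 1.2 | 98.8 |
| red | 12.0 | 2.7 | 97.3 |
| red | 15.0 | 3.8 | 96.7 |
| red | 25.0 | 7.1 | 93.3 |
| red | 40.0 | 11.0 | 89.2 |
| red | 60.0 | 16.8 | 82.6 |
| red | 90.0 | 25.8 | 73.5 |
| ochre | 8.00 | 0.6 | 98.8 |
| ochre | 15.0 | 1.3 | 98.1 |
| ochre | 25.0 | 2.8 | 96.9 |
| ochre | 50.0 | 6.2 | 94.0 |
| ochre | 90.0 | 12.0 | 88.1 |

(each reading ± 0.3 percentage points)

- at the start none of second substrate is dissolved
- the numbers in the tables scatter with a standard deviation of 0.3 percentage points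
- on the list of suspects stand: starting material + free enzyme <-> first complex; first complex -> loaded enzyme + first product; second substrate + loaded enzyme <-> second complex; second complex -> free enzyme + target; gas <-> second substrate

- target at 1.5 h, in percent of the starting material charged
- concentration of second substrate in solution at 25 min, in percent of saturation
- the change that raises the amount of target at 1.5 h, in percent of the starting material charged most ("none" if none brings more than 2 percentage points) (theta / gamma / beta / none)
- amount of target at 1.5 h, in percent of the starting material charged, after theta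

- theta: doubling the saturation concentration of gas, all else as stated
- gamma: doubling the transfer coefficient of the gas, all else as stated
- beta: doubling the amount of free enzyme, all else as stated

- Ochre's last reading gives 26.7 min⁻¹: this is the mean turnover (turnover frequency), target made per enzyme charged and per minute since the start. It is a reading and carries the scatter of 0.3 percentage points on 12.0%.
- If the flask keeps ochre's mean turnover, we get 24.0% of target, and that is our number. On the same footing, doubling free enzyme adds 24 points, but this footing gives no figure for theta or gamma, so we leave the choice of the best change open.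
- The readings hold no column for [second substrate], so we offer no figure of our own for it at 25 min, nor for theta.
- Your forecast says 21.5%, lower than ours, with 90% of saturation at 25 min, beta as the best change and 24% after theta, on the ground that “Doubling enzyme nearly doubles the rate”.

    starting material + free enzyme ⇌ first complex (K = 2.60 L mol⁻¹, k = 2300 L mol⁻¹ s⁻¹)
    first complex → loaded enzyme + first product (k = 2.60 s⁻¹)
    second substrate + loaded enzyme ⇌ second complex (K = 9.50 L mol⁻¹, k = 1700 L mol⁻¹ s⁻¹)
    second complex → free enzyme + target (k = 48.0 s⁻¹)
    gas ⇌ second substrate, rate k5*(csat - [second substrate]) (kL = 5.80 × 10⁻⁴ s⁻¹)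

- The flask gives 22.0%, and 23.8% after theta, while beta is best with a gain of 16 points, against 1.7 points for theta and 1.1 points for gamma. Its [second substrate] stands at 39.5% of saturation at 25 min, not your 90%, on the way from 20.2% at 0.150 h to 52.0% at 0.750 h. The flask's mean turnover comes to 24.5 min⁻¹, below ochre's 26.7 min⁻¹. The neighbour with 0.025 mol% of free enzyme gives 44.1% at the same time, with [second substrate] at 0.00699 M against the flask's 0.0133 M, and its mean turnover is 19.6 min⁻¹.

The data were computed with constants of no real substance; noise was put on by code.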